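| flask | starting material | partner | remark | time |
|---|---|---|---|---|
| Monday's | 0.14 M | 0.63 M | run made earlier |  |
| Saturday's | 0.35 M | 0.63 M | run made earlier |  |
| amber | 0.040 M | 0.630 M |  | 6.0 min |
| violet | 0.12 M | 0.630 M |  | 6.0 min |
| blue | 0.40 M | 0.630 M |  | 6.0 min |

| run | time / min | target / % | starting material / % |
|---|---|---|---|
| Monday's | 0.250 | 2 | 62 |
| Monday's | 0.417 | 0 | 52 |
| Monday's | 0.833 | 7 | 52 |
| Monday's | 1.50 | 4 | 41 |
| Monday's | 3.00 | 24 | 33 |
| Saturday's | 0.250 | 2 | 62 |
| Saturday's | 0.833 | 4 | 49 |
| Saturday's | 1.33 | 6 | 47 |
| Saturday's | 2.00 | 12 | 41 |
| Saturday's | 3.00 | 23 | 38 |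

(scatter of a reading: 2 percentage points)

- the numbers in the tables scatter by 2 percentage points (one standard deviation)
- "hardly changes" means that all values lie within two and a half points (for a concentration: within two and a half percent of the largest)

- [target] at the end for amber, violet, blue, in this order
- the shape of the row from first to last (falls, then rises / rises all the way / rises, then falls / falls all the way / hardly changes)

Late in a run the quick part lies behind you, so read the flask there. In Saturday's run starting material is down to 49% by 0.833 min, well before the last reading. Two times remain. One is the time left, from the last reading to the end. The other is the drain time τ, the pseudo-first-order time constant of the pool u, where u is the fraction of the charge not yet target. Replace the steepening curve by its mean, using Saturday's last two readings: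

τ = Δt / ln(u before / u after) = 7.49 min

time left = 3.00 min

target at the end = 1 − u·exp(−time left/τ) = 48.4%

This is a rough reading, since each point scatters by 2 percentage points, and a constant τ errs if the slope keeps rising. Monday's 24% and Saturday's 23% at 3.00 min, each with that scatter, neither show an effect of charge nor exclude one. I therefore assume one percentage for all the flasks, and my row is 0.0194 M, 0.0581 M, 0.194 M.

The forecast takes about 55%, “Allowing slight slowing”: 0.022 M, 0.066 M, 0.22 M, and rises all the way.

The flasks give 0.0254 M, 0.0720 M, 0.194 M, and rises all the way.

    starting material ⇌ open intermediate (K = 1.10, k = 0.0400 s⁻¹)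
    partner → second intermediate (k = 0.00260 s⁻¹)
    open intermediate + second intermediate → target (k = 0.0280 L mol⁻¹ s⁻¹)
    2 second intermediate → homo product (k = 9.70 × 10⁻⁴ L mol⁻¹ s⁻¹)

Blue keeps close to τ: its own drain time from 3.00 min to 6.00 min is 7.08 min, and target reaches 48.4%. Amber drains faster, in 4.29 min, and reaches 63.5%. Blue stands at 0.194 M partly because of the way back from open intermediate to starting material, acting together with the time allowed: without the way back blue gives 0.248 M, and at a tenfold time it gives 0.400 M.

The runs were generated by integration on assumed constants.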